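**Retrosynthetic overview**

1. The pyran ring of the chroman holds a 2-hydroxybenzyl unit (O1–C8a–C4a–C4) next to a fully substituted C2 that carries O1, CH3 and the C16 chain. This is the retron of an ortho-quinone methide (O1=C8a–C4a=C4) plus a 1,1-disubstituted alkene (C3=C2); O1 ortho and O7 para to C4a make the methide easy to form.
2. Key disconnection: a catalytic asymmetric oxa-[4+2] cycloaddition that forms C3–C4 and O1–C2 in one operation, closes the pyran ring, joins the two halves and sets C2 (S).
3. Methide precursor: C2v-symmetric 5-methylpyrogallol, with O7/O8 tied into a temporary di-tert-butylsilylene ring and C4 added as formaldehyde by boron-templated ortho-hydroxymethylation (temporary dioxaborin ring).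
4. Alkene partner: the C19 tetraene from (2E,6E)-farnesol by acetoacetate chain extension and Wittig methylenation.
5. Ring order: dioxasilole (temporary) → dioxaborin (temporary, opened again) → pyran ring (key step) → dioxasilole removed with fluoride.

Key step: step 7

Assumption: 5-methylpyrogallol is taken as a catalogue compound; the sense of induction of the chiral acid cannot be predicted, so the catalyst antipode that gives the (2S) series is to be fixed in a first test run.

**Route**

Step 1
Reactants: 1 5-methylpyrogallol (5-methylbenzene-1,2,3-triol)
Product: 2 2,2-di-tert-butyl-6-methyl-1,3,2-benzodioxasilol-4-ol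
Conditions: t-Bu2Si(OTf)2 (1.0 equiv), 2,6-lutidine, DMF, 0 °C
Reagents that add atoms: di-tert-butylsilyl bis(trifluoromethanesulfonate), CC(C)(C)[Si](OS(=O)(=O)C(F)(F)F)(OS(=O)(=O)C(F)(F)F)C(C)(C)C
Why: Cyclic silylene protection of a 1,2-diol: after the first Si–O bond the neighbouring hydroxyl should close the five-membered dioxasilole, and because the triol is C2v-symmetric either adjacent pair gives the same product with one terminal OH (the later O1) left free.

Step 2
Reactants: 2 2,2-di-tert-butyl-6-methyl-1,3,2-benzodioxasilol-4-ol
Product: 3 7,8-[(di-tert-butylsilanediyl)bis(oxy)]-5-methyl-2-phenyl-4H-1,3,2-benzodioxaborin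
Conditions: PhB(OH)2, (CH2O)n, EtCO2H (cat.), toluene, reflux, Dean–Stark
Reagents that add atoms: phenylboronic acid, OB(O)c1ccccc1; paraformaldehyde (formaldehyde), C=O
Why: Boronic acid-templated ortho-hydroxymethylation of a phenol: the aryl phenylboronate should deliver formaldehyde through a six-membered transition state to the only free ortho carbon (between OH and CH3), not to the para carbon, and the product is trapped as a stable cyclic boronate.

Step 3
Reactants: 3 7,8-[(di-tert-butylsilanediyl)bis(oxy)]-5-methyl-2-phenyl-4H-1,3,2-benzodioxaborin
Product: 4 2,2-di-tert-butyl-5-(hydroxymethyl)-6-methyl-1,3,2-benzodioxasilol-4-ol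
Conditions: H2O2 (30% aq), THF, 0 °C → rt
Reagents that add atoms: none
Why: Oxidative cleavage of the B-phenyl bond and borate hydrolysis under neutral conditions should free the 2-hydroxybenzyl alcohol without base-induced silyl migration, and the acid-sensitive diol is used without storage.

Step 4
Reactants: 5 (2E,6E)-farnesol
Product: 6 (2E,6E)-farnesyl bromide
Conditions: PBr3 (0.4 equiv), pyridine (cat.), Et2O, −10 °C
Reagents that add atoms: phosphorus tribromide, BrP(Br)Br
Why: SN2 displacement of the activated phosphite at the primary allylic carbon at low temperature should give the bromide without allylic transposition or loss of E geometry; it is used crude.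

Step 5
Reactants: 6 (2E,6E)-farnesyl bromide; 7 ethyl acetoacetate
Product: 9 (5E,9E)-6,10,14-trimethylpentadeca-5,9,13-trien-2-one (farnesylacetone), via alkylated acetoacetate 8 (not isolated)
Conditions: NaOEt, EtOH, 0 °C → rt (7 in excess); then NaOH (aq), 70 °C; then HCl (aq), 50 °C
Reagents that add atoms: none
Why: Acetoacetic ester ketone synthesis: C-alkylation of the stabilised enolate by SN2 at the primary allylic bromide, saponification and decarboxylation of the β-keto acid should give the methyl ketone with the E alkenes untouched.

Step 6
Reactants: 9 (5E,9E)-6,10,14-trimethylpentadeca-5,9,13-trien-2-one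
Product: 10 (5E,9E)-2,6,10,14-tetramethylpentadeca-1,5,9,13-tetraene
Conditions: Ph3PCH3Br, KOtBu, THF, 0 °C → rt
Reagents that add atoms: methyltriphenylphosphonium bromide, C[P+](c1ccccc1)(c1ccccc1)c1ccccc1.[Br-]
Why: Wittig methylenation of an unhindered methyl ketone should give the terminal 1,1-disubstituted alkene; the ylide does not touch the isolated trisubstituted alkenes and no alkene geometry is created.

Step 7
Reactants: 4 2,2-di-tert-butyl-5-(hydroxymethyl)-6-methyl-1,3,2-benzodioxasilol-4-ol; 10 (5E,9E)-2,6,10,14-tetramethylpentadeca-1,5,9,13-tetraene
Product: 12 (2S)-7,8-O-(di-tert-butylsilanediyl)chroman (silylene-protected target), via ortho-quinone methide 11 (not isolated)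
Conditions: IDPi (BINOL-derived imidodiphosphorimidate acid, 5 mol%, the enantiomer that gives the (2S) series), 5 Å MS, CHCl3, −30 °C; 4 added slowly to 10 (1.5 equiv)
Reagents that add atoms: none
Why: Proposed new method: the confined chiral acid ionises the electron-rich benzylic alcohol of 4 (O1 ortho and O7 para to C4a) to the ortho-quinone methide 11, which stays hydrogen-bonded to the chiral anion while the CH2 terminus of the 1,1-disubstituted alkene of 10 attacks the methide carbon (C3–C4) and O1 bonds to the alkene carbon that carries CH3 and the chain (O1–C2) in an asynchronous inverse-electron-demand oxa-Diels–Alder reaction; the closest known reaction types are chiral phosphoric acid and imidodiphosphate catalysed [4+2] cycloadditions of ortho-quinone methides made in situ from 2-hydroxybenzyl alcohols with styrenes and, intramolecularly, with unactivated alkenes, and IDPi-catalysed enantioselective additions to unactivated 1,1-disubstituted alkenes, merged here in an intermolecular reaction of a parent CH2 methide with a 1,1-dialkyl alkene. The pyran ring closes by this [4π+2π] cycloaddition (at its stepwise limit: conjugate addition of the alkene to C4, then six-membered ring closure of O1 on the tertiary C2 cation inside the ion pair). The only new stereocentre, C2, is set by the catalyst: the confined anion must expose one enantiotopic face of the alkene by sorting the small CH3 from the long chain. The step needs site selectivity for the terminal alkene over the three trisubstituted alkenes, which should follow because only that alkene offers an unsubstituted CH2 terminus together with a carbon that stabilises tertiary cation character, a preference a narrow catalyst pocket should sharpen. It also needs cycloaddition to beat Friedel–Crafts self-condensation of 11, for which the bulky silylene on O7/O8 and the C5 methyl shield the nucleophilic C6 position and slow addition keeps 11 dilute. The quaternary ether stereocentre is not epimerisable under the catalytic, low-temperature acid conditions, which should also leave the trisubstituted alkenes unprotonated.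

Step 8
Reactants: 12 (2S)-7,8-O-(di-tert-butylsilanediyl)chroman (silylene-protected target)
Product: 13 (2S)-2,5-dimethyl-2-[(3E,7E)-4,8,12-trimethyltrideca-3,7,11-trien-1-yl]chromane-7,8-diol (CNP0122319.1)
Conditions: Et3N·3HF, THF, 0 °C → rt, argon
Reagents that add atoms: none
Why: Fluoride-driven cleavage of both aryl O–Si bonds (silyl ether deprotection) under buffered, non-basic conditions should free the catechol without aerobic oxidation and without touching the chroman ether, the alkenes or C2.

**Compound list**

1 | 5-methylpyrogallol (5-methylbenzene-1,2,3-triol) | Cc1cc(O)c(O)c(O)c1 | starting material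
2 | 2,2-di-tert-butyl-6-methyl-1,3,2-benzodioxasilol-4-ol | Cc1cc2O[Si](C(C)(C)C)(C(C)(C)C)Oc2c(O)c1 | intermediate
3 | 7,8-[(di-tert-butylsilanediyl)bis(oxy)]-5-methyl-2-phenyl-4H-1,3,2-benzodioxaborin | Cc1cc2O[Si](C(C)(C)C)(C(C)(C)C)Oc2c3OB(c4ccccc4)OCc13 | intermediate
4 | 2,2-di-tert-butyl-5-(hydroxymethyl)-6-methyl-1,3,2-benzodioxasilol-4-ol | Cc1cc2O[Si](C(C)(C)C)(C(C)(C)C)Oc2c(O)c1CO | intermediate
5 | (2E,6E)-farnesol | CC(C)=CCC/C(C)=C/CC/C(C)=C/CO | starting material
6 | (2E,6E)-farnesyl bromide | CC(C)=CCC/C(C)=C/CC/C(C)=C/CBr | intermediate
7 | ethyl acetoacetate | CCOC(=O)CC(C)=O | starting material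
8 | ethyl (4E,8E)-2-acetyl-5,9,13-trimethyltetradeca-4,8,12-trienoate (racemic; not isolated) | CC(C)=CCC/C(C)=C/CC/C(C)=C/CC(C(C)=O)C(=O)OCC | intermediate
9 | (5E,9E)-6,10,14-trimethylpentadeca-5,9,13-trien-2-one (farnesylacetone) | CC(C)=CCC/C(C)=C/CC/C(C)=C/CCC(C)=O | intermediate
10 | (5E,9E)-2,6,10,14-tetramethylpentadeca-1,5,9,13-tetraene | CC(C)=CCC/C(C)=C/CC/C(C)=C/CCC(C)=C | intermediate
11 | 2,2-di-tert-butyl-6-methyl-5-methylidene-1,3,2-benzodioxasilol-4(5H)-one (ortho-quinone methide; not isolated) | O=C1C(=C)C(C)=CC2=C1O[Si](C(C)(C)C)(C(C)(C)C)O2 | intermediate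
12 | (2S)-7,8-[(di-tert-butylsilanediyl)bis(oxy)]-2,5-dimethyl-2-[(3E,7E)-4,8,12-trimethyltrideca-3,7,11-trien-1-yl]chromane | CC(C)=CCC/C(C)=C/CC/C(C)=C/CC[C@@]1(C)CCc2c(C)cc3O[Si](C(C)(C)C)(C(C)(C)C)Oc3c2O1 | intermediate
13 | (2S)-2,5-dimethyl-2-[(3E,7E)-4,8,12-trimethyltrideca-3,7,11-trien-1-yl]chromane-7,8-diol | CC(C)=CCC/C(C)=C/CC/C(C)=C/CC[C@@]1(C)CCc2c(C)cc(O)c(O)c2O1 | target

**Step count and risks**

Total step count: 8. Longest linear sequence: 5 steps (steps 1, 2, 3, 7, 8; the alkene branch 4, 5, 6, 7, 8 is equally long).

Steps most likely to fail:

Step 7 (proposed new method). What may go wrong is insufficient enantiofacial discrimination between CH3 and the chain at the alkene, competing capture of the methide by the trisubstituted alkenes, or acid-triggered cyclisation of the polyene. The fallback uses known chemistry and sets out from boronate 3 and tetraene 10. Heating 3 with excess 10 (toluene, sealed tube, about 180 °C) releases 11 thermally with loss of phenylboronic anhydride, and the uncatalysed inverse-demand hetero-Diels–Alder reaction should give the racemic silylene-protected chroman F1. Preparative chromatography on a chiral stationary phase (cellulose or amylose carbamate) then separates 12 from the (2R)-enantiomer F2, and the route is rejoined at 12.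

Step 2. What may go wrong is cleavage or migration of the strained silylene under hot, acidic, dehydrating conditions, or slow reaction at the hindered carbon between OH and CH3. The fallback sets out from 2. Magnesium phenoxide-directed ortho-formylation (MgCl2, Et3N, (CH2O)n, MeCN, reflux) should give the salicylaldehyde F3, in which the O–H···O=C hydrogen bond holds the free phenol in place. Reduction with NaBH4 (THF/MeOH, −20 °C, NH4Cl quench) then gives 4, so the route is rejoined at 4 without passing through 3.

Step 8. What may go wrong is aerobic oxidation of the freed electron-rich catechol to the ortho-quinone during deprotection and isolation. The fallback sets out from 12. Desilylative acetylation (CsF, Ac2O, DMF, rt) should give the air-stable diacetate F4, which can be purified without precautions. Reductive deacylation (LiAlH4, THF, −20 °C; degassed aqueous tartaric acid work-up) then frees the catechol under reducing conditions and rejoins the route at 13.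

**Further compounds**

F1 | step 7 | racemic 7,8-O-(di-tert-butylsilanediyl)-protected chroman (racemate of 12) | CC(C)=CCC/C(C)=C/CC/C(C)=C/CCC1(C)CCc2c(C)cc3O[Si](C(C)(C)C)(C(C)(C)C)Oc3c2O1
F2 | step 7 | (2R)-enantiomer of 12 | CC(C)=CCC/C(C)=C/CC/C(C)=C/CC[C@]1(C)CCc2c(C)cc3O[Si](C(C)(C)C)(C(C)(C)C)Oc3c2O1
F3 | step 2 | 2,2-di-tert-butyl-4-hydroxy-6-methyl-1,3,2-benzodioxasilole-5-carbaldehyde | Cc1cc2O[Si](C(C)(C)C)(C(C)(C)C)Oc2c(O)c1C=O
F4 | step 8 | (2S)-7,8-di-O-acetyl derivative of 13 | CC(C)=CCC/C(C)=C/CC/C(C)=C/CC[C@@]1(C)CCc2c(C)cc(OC(C)=O)c(OC(C)=O)c2O1
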